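The runs come from a simulation from invented constants, noise included.

4 questions stand on this flask, and they come down to one decision at 12 min: do I leave it, add catalyst, take out target or warm it?

in all of them: catalyst 10 mol%
- maple: starting material 1 M; coupling partner 3 equiv; second substrate 0.50 equiv; protic impurity 0.050 M; temperature −20 °C; the very flask that is asked about, followed so far
- ash: starting material 1 M; coupling partner 3 equiv; second substrate 0.50 equiv; protic impurity 0.050 M; temperature −25 °C; run made earlier
- flask: starting material 1.0 M; coupling partner 3.00 equiv; second substrate 0.500 equiv; protic impurity 0.0500 M; temperature −20 °C; time 12 min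

| run | time / min | target / % | starting material / % |
|---|---|---|---|
| maple | 0.500 | 26.4 | 76.3 |
| maple | 1.00 | 37.3 | 63.4 |
| maple | 2.00 | 50.9 | 50.1 |
| maple | 4.00 | 62.7 | 37.2 |
| maple | 8.00 | 70.3 | 29.9 |
| ash | 0.500 | 16.8 | 84.1 |
| ash | 1.00 | 26.8 | 72.5 |
| ash | 2.00 | 43.2 | 56.8 |
| ash | 4.00 | 57.8 | 41.5 |
| ash | 8.00 | 69.4 | 30.2 |

(scatter of a reading: 1 percentage point)

- epsilon: change nothing and wait 12 min more
- beta: at 12 min add catalyst, 50.0 % of the amount charged, then wait 12 min
- eta: at 12 min take out 90 % of the target then present, then wait 12 min
- delta: at 12 min raise the temperature by 20 K, then wait 12 min

- removed target is counted in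
- additions bring no volume worth counting

- target, in percent of the starting material first charged, at 12 min
- which option adds most target ("none" when 2 percentage points or less is all one gets) (epsilon / beta / eta / delta / none)
- target present, with what was taken out counted in, in percent of the starting material first charged, after epsilon
- target present, with what was taken out counted in, in percent of the starting material first charged, after beta

Maple is this very flask followed so far, and its two columns sum close to the charge, so I read target as whatever starting material has gone. The curve looks like a stall, but its last two readings give 0.0546 min⁻¹ as the tail constant, the pseudo-first-order slope of the logarithm of starting material over the last readings of a run. This is a reading and carries their scatter.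

Carrying that slope forward from the last reading, I get a logarithmic conversion of 1.43 and so 76.0 % target at 12 min. Waiting 12 min more gives 87.5 %.

Maple's last reading also stands 0.770 above the line of the tail constant drawn back to the start, and I take this as the early burst of fresh catalyst. My assumption is that the added catalyst repeats that burst and raises the tail, both in proportion to its amount, which gives 93.9 %, more than waiting.

Target appears nowhere in this reckoning, so I expect nothing extra from removing it. Colder ash reads a tail of 0.0795 min⁻¹, larger than maple's, so I don't expect warming to pay either. I would add catalyst.

The forecast also chooses beta, with 72 % now, 73.5 % after waiting and 85 % after adding catalyst. Its ground is: “I read the stall as catalyst death, faster when warmer, rather than equilibrium”. We part on waiting, where my figure stands above the forecast's.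

The flask gives 76.7 % at 12 min, 87.0 % after waiting and 92.5 % after adding catalyst. The best option is beta, with a gain of 16 percentage points against 10 points for waiting, 10 points for removing target and 8.9 points for warming.

    catalyst ⇌ dormant form (K = 6.67, k = 0.00828 s⁻¹, Ea = 75.0 kJ mol⁻¹, ΔH = 60.0 kJ mol⁻¹)
    second substrate + coupling partner + catalyst → catalyst + second product (k = 0.0786 M⁻² s⁻¹, Ea = 41.0 kJ mol⁻¹)
    starting material + coupling partner + catalyst → catalyst + target (k = 0.0378 M⁻² s⁻¹, Ea = 49.0 kJ mol⁻¹)
    coupling partner + protic impurity → quenched reagent (k = 0.0374 M⁻¹ s⁻¹, Ea = 36.0 kJ mol⁻¹)
    (constants at −20 °C)

The flask slows without stopping, and part of the reason is the catalyst's exchange with the dormant form, acting together with the early hour of the reading. The run without that exchange stands at 98.9 % at 12 min instead of 76.7 %, and the flask left ten times as long reaches 99.8 %. At 12.0 min the dormant form stands at 86.9 % and the free catalyst at 13.1 %, each in percent of the catalyst charged. Starting from 76.7 %, the tail constant gives 87.9 % after 12 min, where the flask has 87.0 %.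

For the neighbour charged with 1.80 equiv of coupling partner, I scale my logarithmic conversion, tail included, by the ratio of the charges, since the step that forms target is first order in coupling partner; that gives a tail of 0.0328 min⁻¹ and 57.5 % target at 12 min. The simulation of that neighbour gives 54.7 %.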